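**Retrosynthetic overview**
1. Target ⇐ tetracyclic aryl ketone 14 (Wolff–Kishner reduction, both silyl ethers lost in the same pot) ⇐ α-ketol 13 (SmI2).
2. 13 ⇐ 12 by a 5-exo reductive Heck cyclisation: one syn addition makes the aryl–C bond at the benzylic ring-fusion carbon and the C–H at the aryl-bearing carbon.
3. 12 ⇐ aldehyde 11 + cyclobutenone 7 by an enantioselective carbene-catalysed cross-benzoin: the aldehyde carbon reacts as an acyl anion with the ketone carbon (key C–C bond, first stereocentre).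
4. 7 ⇐ aryl alkyne 3 + tetramethylketeniminium ([2+2]); 11 ⇐ 2,4-dihydroxy-6-methoxybenzaldehyde + prenal, then triflation.
5. Ring order: chromene ring (in 11) and cyclobutene ring (in 7) first, cyclopentane ring last (step 7).

Assumption: the (5aR,10bS) aminoindanol triazolium salt is taken to give (R)-12; if the induction runs the other way, the (5aS,10bR) salt is used.

**Route**

Step 1
Reactants: 1 3,4-dihydroxybenzaldehyde
Product: 2 3,4-bis[(tert-butyldimethylsilyl)oxy]benzaldehyde
Conditions: TBSCl (2.4 equiv), imidazole (5 equiv), DMF, 23 °C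
Reagents that add atoms: tert-butyldimethylsilyl chloride, CC(C)(C)[Si](C)(C)Cl
Why: Imidazole-promoted silyl ether formation on both phenols gives aryl silyl ethers that should survive steps 2–8 and are cleaved by the base of step 9; no stereocentre.

Step 2
Reactants: 2 3,4-bis[(tert-butyldimethylsilyl)oxy]benzaldehyde
Product: 3 4-ethynyl-1,2-bis[(tert-butyldimethylsilyl)oxy]benzene
Conditions: TMSCHN2 (1.3 equiv), LDA (1.3 equiv), THF, −78 °C; then 2, −78 → 23 °C
Reagents that add atoms: (trimethylsilyl)diazomethane, C[Si](C)(C)C=[N+]=[N-]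
Why: Colvin rearrangement (addition of the lithiated diazomethane, Peterson elimination, 1,2-shift in the alkylidene carbene) turns the aryl aldehyde into the terminal alkyne without the carbonate/methanol conditions that would cleave aryl silyl ethers.

Step 3
Reactants: 3 4-ethynyl-1,2-bis[(tert-butyldimethylsilyl)oxy]benzene; 4 1-chloro-N,N,2-trimethylprop-1-en-1-amine
Product: 7 3-{3,4-bis[(tert-butyldimethylsilyl)oxy]phenyl}-4,4-dimethylcyclobut-2-en-1-one, via keteniminium trichlorozincate 5 (not isolated), via cyclobuteniminium trichlorozincate 6 (not isolated)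
Conditions: 4 (1.2 equiv), ZnCl2 (1.2 equiv), CH2Cl2, 0 °C; then 3, 40 °C; then H2O, 23 °C
Reagents that add atoms: water, O; zinc chloride, Cl[Zn]Cl (only in the counter-ion of 5 and 6)
Why: Ghosez keteniminium–alkyne [2+2] cycloaddition: the central carbon of 5 bonds to the terminal alkyne carbon (aryl-stabilised vinyl cation), so the aryl group ends next to CMe2 in 6, and hydrolysis of the iminium gives enone 7, which has no stereocentre and no enolisable hydrogen.

Step 4
Reactants: 8 2,4-dihydroxy-6-methoxybenzaldehyde; 9 3-methylbut-2-enal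
Product: 10 5-hydroxy-7-methoxy-2,2-dimethyl-2H-chromene-6-carbaldehyde
Conditions: ethylenediammonium diacetate (20 mol %), xylenes, 140 °C, Dean–Stark
Reagents that add atoms: none
Why: Formal [3+3] chromene annulation (C-alkylation/dehydration to an ortho-quinone methide, then oxa-6π electrocyclisation): the 2-OH is locked by its hydrogen bond to CHO, so the free 4-OH and the carbon between the two hydroxyls react, as is usual for 2,4-dihydroxyaryl carbonyl compounds.

Step 5
Reactants: 10 5-hydroxy-7-methoxy-2,2-dimethyl-2H-chromene-6-carbaldehyde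
Product: 11 6-formyl-7-methoxy-2,2-dimethyl-2H-chromen-5-yl trifluoromethanesulfonate
Conditions: Tf2O (1.2 equiv), pyridine (3 equiv), CH2Cl2, −20 → 0 °C
Reagents that add atoms: trifluoromethanesulfonic anhydride, O=S(=O)(OS(=O)(=O)C(F)(F)F)C(F)(F)F
Why: Phenol O-triflation turns the chelated 5-OH into the aryl electrophile for step 7 at the ring position (meta to both oxygens) that electrophilic substitution cannot reach.

Step 6
Reactants: 7 3-{3,4-bis[(tert-butyldimethylsilyl)oxy]phenyl}-4,4-dimethylcyclobut-2-en-1-one; 11 6-formyl-7-methoxy-2,2-dimethyl-2H-chromen-5-yl trifluoromethanesulfonate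
Product: 12 6-{[(1R)-3-{3,4-bis[(tert-butyldimethylsilyl)oxy]phenyl}-1-hydroxy-4,4-dimethylcyclobut-2-en-1-yl]carbonyl}-7-methoxy-2,2-dimethyl-2H-chromen-5-yl trifluoromethanesulfonate
Conditions: 7 (1.5 equiv), (5aR,10bS)-2-(pentafluorophenyl)-5a,10b-dihydro-4H,6H-indeno[2,1-b][1,2,4]triazolo[4,3-d][1,4]oxazin-2-ium tetrafluoroborate (20 mol %), i-Pr2NEt (20 mol %), 4 Å sieves, THF, 0 → 23 °C
Reagents that add atoms: none
Why: Proposed new method: an intermolecular enantioselective carbene-catalysed aldehyde–ketone cross-benzoin, in which the triazolylidene adds to the aldehyde of 11 to give the Breslow intermediate (acyl anion equivalent) that adds 1,2 to the strain-activated C=O of 7 on the face chosen by the aminoindanol backbone (small vinyl CH against bulky CMe2) and so sets the (R)-carbinol; homo-benzoin of 11 is blocked by its two ortho substituents, 1,4-addition is blocked by the fully substituted β-carbon of 7, and rehybridisation of the cyclobutenone carbonyl makes the adduct downhill; the closest known reactions are carbene-catalysed cross-benzoin additions of aldehydes to activated ketones and intramolecular aldehyde–ketone benzoin cyclisations.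

Step 7
Reactants: 12 the (R)-cyclobutenyl aryl ketol from step 6
Product: 13 (R,R,R)-tetracyclic α-ketol (cis-fused hydroxy-cyclobuta-cyclopentanone across chromene C5/C6; silyloxyphenyl group exo)
Conditions: Pd(OAc)2 (10 mol %), XPhos (20 mol %), HCO2Na (3 equiv), DMF, 45 °C
Reagents that add atoms: none
Why: Intramolecular reductive Heck reaction: after oxidative addition into the aryl triflate, 5-exo-trig syn-carbopalladation can reach the cyclobutene only from the face of the aroyl group, which fixes the cis ring fusion and puts palladium on the aryl-bearing carbon cis to the new aryl–C bond; as no syn β-hydrogen exists, formate delivers hydride with retention and the silyloxyphenyl group ends trans to the new bond.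

Step 8
Reactants: 13 (R,R,R)-tetracyclic α-ketol
Product: 14 (S,S,S)-tetracyclic ketone (H in place of the tertiary OH)
Conditions: SmI2 (2.5 equiv), THF/MeOH 20:1, −78 → −20 °C
Reagents that add atoms: none
Why: SmI2 reductive cleavage of the C–O bond alpha to the aryl ketone, with in situ protonation by MeOH, can only give the cis-fused four/five ring junction, so the new CH is dictated by the two stereocentres already present.

Step 9
Reactants: 14 (S,S,S)-tetracyclic ketone
Product: 16 CNP0207533.1 (target), via free-catechol hydrazone 15 (not isolated)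
Conditions: N2H4·H2O (20 equiv), KOH (10 equiv), diethylene glycol, 120 °C then 190 °C, argon; aq NH4Cl work-up
Reagents that add atoms: hydrazine hydrate, NN.O (nitrogen is carried only in 15 and leaves as N2)
Why: Wolff–Kishner reduction (Huang-Minlon procedure) takes the aryl ketone through hydrazone 15 to the benzylic CH2 while hot KOH cleaves both aryl silyl ethers; the CH alpha to C=N is held cis by the ring fusion and the other two stereocentres are not acidic.

**Compound list**
1 | 3,4-dihydroxybenzaldehyde | O=Cc1ccc(O)c(O)c1 | starting material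
2 | 3,4-bis[(tert-butyldimethylsilyl)oxy]benzaldehyde | O=Cc1ccc(O[Si](C)(C)C(C)(C)C)c(O[Si](C)(C)C(C)(C)C)c1 | intermediate
3 | 4-ethynyl-1,2-bis[(tert-butyldimethylsilyl)oxy]benzene | C#Cc1ccc(O[Si](C)(C)C(C)(C)C)c(O[Si](C)(C)C(C)(C)C)c1 | intermediate
4 | 1-chloro-N,N,2-trimethylprop-1-en-1-amine | CC(C)=C(Cl)N(C)C | starting material
5 | N,N-dimethyl-2-methylprop-1-en-1-ylideneammonium trichlorozincate (tetramethylketeniminium salt, formed in the flask) | CC(C)=C=[N+](C)C.Cl[Zn-](Cl)Cl | intermediate
6 | N-(3-{3,4-bis[(tert-butyldimethylsilyl)oxy]phenyl}-4,4-dimethylcyclobut-2-en-1-ylidene)-N-methylmethanaminium trichlorozincate (formed in the flask) | C[N+](C)=C1C=C(c2ccc(O[Si](C)(C)C(C)(C)C)c(O[Si](C)(C)C(C)(C)C)c2)C1(C)C.Cl[Zn-](Cl)Cl | intermediate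
7 | 3-{3,4-bis[(tert-butyldimethylsilyl)oxy]phenyl}-4,4-dimethylcyclobut-2-en-1-one | O=C1C=C(c2ccc(O[Si](C)(C)C(C)(C)C)c(O[Si](C)(C)C(C)(C)C)c2)C1(C)C | intermediate
8 | 2,4-dihydroxy-6-methoxybenzaldehyde | COc1cc(O)cc(O)c1C=O | starting material
9 | 3-methylbut-2-enal (prenal) | CC(C)=CC=O | starting material
10 | 5-hydroxy-7-methoxy-2,2-dimethyl-2H-chromene-6-carbaldehyde | COc1cc2c(c(O)c1C=O)C=CC(C)(C)O2 | intermediate
11 | 6-formyl-7-methoxy-2,2-dimethyl-2H-chromen-5-yl trifluoromethanesulfonate | COc1cc2c(c(OS(=O)(=O)C(F)(F)F)c1C=O)C=CC(C)(C)O2 | intermediate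
12 | 6-{[(1R)-3-{3,4-bis[(tert-butyldimethylsilyl)oxy]phenyl}-1-hydroxy-4,4-dimethylcyclobut-2-en-1-yl]carbonyl}-7-methoxy-2,2-dimethyl-2H-chromen-5-yl trifluoromethanesulfonate | COc1cc2c(c(OS(=O)(=O)C(F)(F)F)c1C(=O)[C@@]1(O)C=C(c3ccc(O[Si](C)(C)C(C)(C)C)c(O[Si](C)(C)C(C)(C)C)c3)C1(C)C)C=CC(C)(C)O2 | intermediate
13 | tetracyclic α-ketol: 7-methoxy-2,2-dimethyl-2H-chromene carrying across C5/C6 the five-membered ring C6–C(=O)–C(OH)–CH–C5, whose C(OH) and CH are also bridged by CMe2–CH(Ar) to a cis-fused cyclobutane; C(OH) R, ring-fusion CH R, CH(Ar) R; Ar = 3,4-bis(TBSO)phenyl on the same face as OH and the ring-fusion H | COc1cc2c(c3c1C(=O)[C@@]1(O)[C@@H]3[C@H](c3ccc(O[Si](C)(C)C(C)(C)C)c(O[Si](C)(C)C(C)(C)C)c3)C1(C)C)C=CC(C)(C)O2 | intermediate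
14 | tetracyclic ketone: as 13 with H in place of OH; CH next to C=O S, benzylic ring-fusion CH S, CH(Ar) S | COc1cc2c(c3c1C(=O)[C@H]1[C@@H]3[C@H](c3ccc(O[Si](C)(C)C(C)(C)C)c(O[Si](C)(C)C(C)(C)C)c3)C1(C)C)C=CC(C)(C)O2 | intermediate
15 | hydrazone of the desilylated ketone (free catechol; S,S,S; formed in the flask) | COc1cc2c(c3c1C(=NN)[C@H]1[C@@H]3[C@H](c3ccc(O)c(O)c3)C1(C)C)C=CC(C)(C)O2 | intermediate
16 | CNP0207533.1: as 14 with CH2 in place of C=O and a free 3,4-dihydroxyphenyl group; CH next to CH2 S, benzylic ring-fusion CH R, CH(Ar) S | COc1cc2c(c3c1C[C@H]1[C@@H]3[C@H](c3ccc(O)c(O)c3)C1(C)C)C=CC(C)(C)O2 | target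

**Step count and risk**
Total: 9 steps. Longest linear sequence: 7 steps (1, 2, 3, 6, 7, 8, 9); steps 4 and 5 make the second fragment.

Most likely to fail:

Step 6. The doubly ortho-substituted, electron-rich aldehyde may form the Breslow intermediate slowly. The carbene can instead attack the cyclobutenone and open it by C–C cleavage, the α-ketol can ring-expand under base, and the ee is untested. The fallback sets out from 7 and 11 and comes back at 13, replacing steps 6 and 7. The stereocentre is set by copper hydride instead: 7 is reduced 1,4 with Cu(OAc)2, (R)-DTBM-SEGPHOS (or its antipode, whichever gives the R ketone) and MeSiH(OMe)2 in toluene at 0 °C to {[(3R)-3-{3,4-bis[(tert-butyldimethylsilyl)oxy]phenyl}-4,4-dimethylcyclobut-1-en-1-yl]oxy}dimethoxy(methyl)silane F1. Dilute HCl in THF hydrolyses this to (R)-3-{3,4-bis[(tert-butyldimethylsilyl)oxy]phenyl}-2,2-dimethylcyclobutan-1-one F2. Palladium-catalysed α-arylation of F2 with 11 (Pd2(dba)3, XPhos, K3PO4, toluene, 90 °C) gives, under thermodynamic control, the trans keto-aldehyde (2R,3R)-2-(6-formyl-7-methoxy-2,2-dimethyl-2H-chromen-5-yl)-3-{3,4-bis[(tert-butyldimethylsilyl)oxy]phenyl}-4,4-dimethylcyclobutan-1-one F3. An intramolecular carbene-catalysed aldehyde–ketone benzoin (2-(pentafluorophenyl)-6,7-dihydro-5H-pyrrolo[2,1-c][1,2,4]triazol-2-ium tetrafluoroborate, Et3N, CH2Cl2) then closes the five-membered ring to 13.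

Step 7. The tertiary cyclobutenol can open thermally (hence 45 °C). The palladium alkoxide or the cyclobutyl–palladium species can undergo β-carbon scission, and the aryl–palladium can be reduced before it cyclises. The fallback sets out from 11 (with 7) and comes back at 13. Miyaura borylation of 11 (Pd(dppf)Cl2, B2pin2, KOAc, dioxane, 80 °C) gives 7-methoxy-2,2-dimethyl-5-(4,4,5,5-tetramethyl-1,3,2-dioxaborolan-2-yl)-2H-chromene-6-carbaldehyde F4. The cross-benzoin of step 6 with 7 then gives the (R)-boronate ketol F5. A rhodium-catalysed intramolecular hydroarylation ([Rh(cod)OH]2, dioxane/H2O, 40 °C) closes the ring: aryl–rhodium adds syn across the cyclobutene and the alkyl–rhodium is protonated with retention, which is the same stereochemical outcome as step 7 and gives 13.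

Step 9. Hydrazone formation at the hindered ketone may be slow. The methoxy group ortho to C=N may be cleaved at 190 °C, traces of air would make diimide (which reduces the chromene alkene), and the catecholate is air-sensitive. The fallback sets out from 14 and comes back at 16. NaBH4 (THF/MeOH, 0 °C) gives the benzylic alcohol F6 (carbinol configuration immaterial). Ionic deoxygenation (Et3SiH, BF3·OEt2, CH2Cl2, −78 °C) gives the bis-silyl ether of the target F7. Buffered fluoride (TBAF, AcOH, THF, 0 °C) then gives 16.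

**Further compounds**
F1 | step 6 | {[(3R)-3-{3,4-bis[(tert-butyldimethylsilyl)oxy]phenyl}-4,4-dimethylcyclobut-1-en-1-yl]oxy}dimethoxy(methyl)silane | CO[Si](C)(OC)OC1=C[C@H](c2ccc(O[Si](C)(C)C(C)(C)C)c(O[Si](C)(C)C(C)(C)C)c2)C1(C)C
F2 | step 6 | (R)-3-{3,4-bis[(tert-butyldimethylsilyl)oxy]phenyl}-2,2-dimethylcyclobutan-1-one | O=C1C[C@H](c2ccc(O[Si](C)(C)C(C)(C)C)c(O[Si](C)(C)C(C)(C)C)c2)C1(C)C
F3 | step 6 | (2R,3R)-2-(6-formyl-7-methoxy-2,2-dimethyl-2H-chromen-5-yl)-3-{3,4-bis[(tert-butyldimethylsilyl)oxy]phenyl}-4,4-dimethylcyclobutan-1-one | COc1cc2c(c(c1C=O)[C@@H]1C(=O)C(C)(C)[C@H]1c1ccc(O[Si](C)(C)C(C)(C)C)c(O[Si](C)(C)C(C)(C)C)c1)C=CC(C)(C)O2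
F4 | step 7 | 7-methoxy-2,2-dimethyl-5-(4,4,5,5-tetramethyl-1,3,2-dioxaborolan-2-yl)-2H-chromene-6-carbaldehyde | COc1cc2c(c(B3OC(C)(C)C(C)(C)O3)c1C=O)C=CC(C)(C)O2
F5 | step 7 | [(1R)-3-{3,4-bis[(tert-butyldimethylsilyl)oxy]phenyl}-1-hydroxy-4,4-dimethylcyclobut-2-en-1-yl][7-methoxy-2,2-dimethyl-5-(4,4,5,5-tetramethyl-1,3,2-dioxaborolan-2-yl)-2H-chromen-6-yl]methanone | COc1cc2c(c(B3OC(C)(C)C(C)(C)O3)c1C(=O)[C@@]1(O)C=C(c3ccc(O[Si](C)(C)C(C)(C)C)c(O[Si](C)(C)C(C)(C)C)c3)C1(C)C)C=CC(C)(C)O2
F6 | step 9 | benzylic alcohol from 14 (C=O reduced to CH–OH; other centres as in 14) | COc1cc2c(c3c1[C@H](O)[C@H]1[C@@H]3[C@H](c3ccc(O[Si](C)(C)C(C)(C)C)c(O[Si](C)(C)C(C)(C)C)c3)C1(C)C)C=CC(C)(C)O2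
F7 | step 9 | bis(tert-butyldimethylsilyl) ether of the target | COc1cc2c(c3c1C[C@H]1[C@@H]3[C@H](c3ccc(O[Si](C)(C)C(C)(C)C)c(O[Si](C)(C)C(C)(C)C)c3)C1(C)C)C=CC(C)(C)O2
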